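I began from 40.0%, the conversion ceiling: partner charged minus protic impurity charged, divided by starting material charged, which is the share of the starting material that partner can still pay for if each molecule of impurity spends one partner and each turnover another.

| setting | teal | red | ash | birch | larch | alder |
|---|---|---|---|---|---|---|
| starting material | 0.12 M | 0.12 M | 0.12 M | 0.12 M | 0.12 M | 0.12 M |
| partner | 0.060 M | 0.060 M | 0.0600 M | 0.0600 M | 0.0600 M | 0.0600 M |
| protic impurity | 0.017 M | 0.026 M | 0.0120 M | 0.0120 M | 0.0120 M | 0.0120 M |
| temperature | −10 °C | 18 °C | 25 °C | 10 °C | 40 °C | −5 °C |
| remark | run made earlier | run made earlier |  |  |  |  |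
| time |  |  | 8.0 h | 8.0 h | 8.0 h | 8.0 h |

| run | time / h | target / % | starting material / % |
|---|---|---|---|
| teal | 3.00 | 6 | 97 |
| teal | 5.00 | 10 | 94 |
| teal | 8.00 | 11 | 88 |
| teal | 12.0 | 14 | 84 |
| teal | 15.0 | 17 | 81 |
| teal | 25.0 | 26 | 79 |
| teal | 30.0 | 29 | 75 |
| red | 1.00 | 13 | 90 |
| red | 2.00 | 18 | 79 |
| red | 3.00 | 19 | 79 |
| red | 4.00 | 25 | 71 |
| red | 5.00 | 22 | 68 |
| red | 6.00 | 27 | 70 |

(scatter of a reading: 2 percentage points)

* the best flask by amount of target, in percent of the starting material charged; "all alike" if 1.5 percentage points covers them all (ash / birch / larch / alder / all alike)
* amount of target at the end, in percent of the starting material charged, ash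
* amount of target at the end, in percent of the starting material charged, birch
* amount of target at the end, in percent of the starting material charged, larch
* amount of target at the end, in percent of the starting material charged, alder

I took these two amounts, spare partner and starting material, from the red run. There the spare partner was 0.0340 M against 0.12 M of starting material, a ceiling of 28.3%, and target read 27% at 6.00 h, close to it within the scatter of 2 percentage points, with 70% of starting material remaining. In the red run partner was the limiting reagent, charged at less than the starting material. The cold teal run, with a ceiling of 35.8%, read 11% at 8.00 h and 29% at 30.0 h, still below it, so I expected alder to fall short of the ceiling at 8.0 h. I committed to conversion near 40.0% in the warm flasks, and I counted any shortfall of target below that as a small correction to be reckoned separately.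

The forecast named ash best, with 38.5% there, 33% in birch, 37% in larch and 18% in alder, its shading of larch resting on “hinting at a side loss when warm”.

The flasks gave 27.0% in ash, 30.9% in birch, 25.4% in larch and 15.7% in alder, so birch held the most target. In the ash flask, conversion stood at 40.0%, level with the ceiling, with partner at 0% of its charge, and the isomer of the product held 13.0% at 8.00 h. The ceiling minus that isomer is 27.0%, which is the target the ash flask showed.

    starting material + partner → target, rate k1*[starting material]^2*[partner]^0.5 (k = 10.0 /M^1.5/h, Ea = 52.0 kJ/mol)
    target ⇌ isomer of the product (K = 1.70, k = 0.0710 /h, Ea = 95.0 kJ/mol, ΔH = −56.0 kJ/mol)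
    partner + protic impurity → quenched reagent (k = 140 /M/h, Ea = 68.0 kJ/mol)
    (constants at 25 °C)

In a neighbour of birch charged with 0.24 M of partner, the ceiling becomes 190%, above the whole charge, so it sets no stop within the charge. That flask gave 54.8% of target at 8.00 h, with 42.5% of starting material and 66% of its partner still there.

Readings and results are simulated on assumed constants; scatter was added.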